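- I choose to reckon these flasks in amounts rather than times, since oak gains 7.3% of target by 0.667 min but 5 percentage points over its last 5.00 min.

| flask | electrophile | nucleophile | remark | time |
|---|---|---|---|---|
| oak | 10 mM | 4 mM | run made earlier |  |
| ochre | 10 mM | 8.00 mM |  | 8.0 min |
| teal | 10 mM | 10.0 mM |  | 8.0 min |
| blue | 10 mM | 14.0 mM |  | 8.0 min |

oak run (percent of the electrophile charged)

| time / min | electrophile / % | target / % |
|---|---|---|
| 0.667 | 93.7 | 7.3 |
| 1.33 | 89.4 | 9.5 |
| 3.00 | 87.4 | 14.3 |
| 8.00 | 81.7 | 19.3 |

(scatter of a reading: 1 percentage point)

- a reading or a percentage of target counts all its forms, free or not

- part of the electrophile that has reacted at the end, ochre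
- part of the electrophile that has reacted at the end, teal
- part of the electrophile that has reacted at the end, blue
- what raising the concentration of nucleophile from its lowest to its highest value here does to the part of the electrophile that has reacted (changes below 5 percentage points count as none) (it rises / no change / it falls)

- Two amounts matter in oak: the 1.93 mM of target made by 8.00 min, and the 4 mM of nucleophile charged.
- The nucleophile is the limiting reagent here, since oak charges less of it than of electrophile and still holds 81.7% of its electrophile at that time.
- Their ratio is 0.482, taken from a single target reading whose scatter is 1 point, and I carry it as the return, target made per nucleophile charged.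
- The even case, one nucleophile for each target, is the zero of my scale and gives a return of one; oak's reading lies below that, at 2.07 nucleophile charged for each target made.
- Holding the return fixed, I multiply it by the nucleophile charge and divide by the electrophile charge, which gives 38.6% for ochre, 48.2% for teal and 67.5% for blue.
- The forecast gives lower figures than mine, 37%, 44% and 57%, with the trend as it rises, and it weighs a reversible reaction against the case where “the target ties up a second nucleophile”.
- The flasks give 33.9% in ochre, 40.5% in teal and 51.8% in blue, and from lowest to highest charge it rises, by 18 points; at 8.00 min ochre holds 3.29 mM of protonated nucleophile beside 3.39 mM of target.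

    electrophile + nucleophile → acid set free + target (k = 41.0 /M/min)
    nucleophile + acid set free ⇌ protonated nucleophile, settled at all times (K = 1.40 × 10⁵ /M)
    nucleophile ⇌ dormant form (K = 0.400, k = 2.10 /min)
    2 nucleophile → self-condensation product (k = 17.0 /M/min)
    nucleophile + target ⇌ idle adduct, settled at all times (K = 140 /M)

- I now take oak's return of 0.482 to the neighbour of ochre charged with 40 mM of electrophile: times 8.00 mM of nucleophile, over that charge, it gives 9.64%, and that flask reaches 10.7%, with 0.36% of its nucleophile left unbound.

The runs stem from a simulated flask on assumed constants, noise included.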